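Everything rests on cutting the O1–C2 ether bond of ring C while raising ring B (a C2'/C5' hydroquinone whose C1' carries C2) to the quinone level. The precursor is then an open (R)-α-methoxydihydrochalcone bearing a 5-methoxy-1,4-benzoquinone, an isomer of the closed flavanonol. In one operation the C2 methylene tautomerises into the C2=C1'–C2'=O ortho-quinone methide (stabilised by the para C4'-OMe). The ring A phenol oxygen then adds to C2 (6-exo-trig), ring B re-aromatises to the free hydroquinone, and C2 is set trans to C3. C3 comes from methyl (R)-glycidate, and C5-OH is unmasked last.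

Key step: step 7

Remark: flavonoid numbering (ring C: O1, C2, C3, C4; ring A: C4a to C8a; ring B: primed) is used for open-chain precursors as well. The (2R,3R) descriptors of the target correspond to the 2,3-trans relationship. Compounds 1, 2 and 7 are taken as commercial.

Step 1
Reactants: 1 1-bromo-2,4,5-trimethoxybenzene; 2 methyl (R)-glycidate (methyl (2R)-oxirane-2-carboxylate)
Product: 4 methyl (R)-2-hydroxy-3-(2,4,5-trimethoxyphenyl)propanoate, via arylmagnesium bromide 3 (not isolated)
Conditions: 1, Mg, THF, reflux; then CuBr·SMe2 (10 mol %), 2, THF, −40 → −20 °C; aqueous work-up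
Reagents that add atoms: none
Why: Copper-catalysed Grignard opening of a terminal epoxide (SN2 at the unsubstituted CH2) should outrun addition to the ester at low temperature, and because the C–O bond at the stereocentre is not touched, the (R) configuration of 2 passes unchanged into 4.

Step 2
Reactants: 4 methyl (R)-2-hydroxy-3-(2,4,5-trimethoxyphenyl)propanoate
Product: 5 methyl (R)-2-methoxy-3-(2,4,5-trimethoxyphenyl)propanoate
Conditions: MeI (excess), Ag2O, 4 Å MS, MeCN, 23 °C, dark
Reagents that add atoms: iodomethane, CI
Why: Purdie methylation etherifies the secondary alcohol under essentially neutral conditions, so the enolisable α-stereocentre (the future C3) should not racemise.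

Step 3
Reactants: 5 methyl (R)-2-methoxy-3-(2,4,5-trimethoxyphenyl)propanoate
Product: 6 (R)-N,2-dimethoxy-N-methyl-3-(2,4,5-trimethoxyphenyl)propanamide
Conditions: MeNH(OMe)·HCl, iPrMgCl, THF, −20 → 0 °C
Reagents that add atoms: N,O-dimethylhydroxylamine hydrochloride, CNOC.Cl
Why: Weinreb amide formation by aminolysis of the ester with the chloromagnesium amide made in the flask is fast at low temperature, where α-alkoxy esters should keep their configuration.

Step 4
Reactants: 7 3,4,5-trimethoxyphenol
Product: 8 1,2,3-trimethoxy-5-(methoxymethoxy)benzene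
Conditions: MOMCl, iPr2NEt, CH2Cl2, 0 → 23 °C
Reagents that add atoms: chloromethyl methyl ether, COCCl
Why: O-alkylation of the phenol (MOM protection) masks the future O1 and installs a strong directing group for the metalation that follows.

Step 5
Reactants: 8 1,2,3-trimethoxy-5-(methoxymethoxy)benzene; 6 (R)-N,2-dimethoxy-N-methyl-3-(2,4,5-trimethoxyphenyl)propanamide
Product: 10 (R)-2-methoxy-1-[2,3,4-trimethoxy-6-(methoxymethoxy)phenyl]-3-(2,4,5-trimethoxyphenyl)propan-1-one, via aryllithium 9 (not isolated)
Conditions: 8, n-BuLi, THF, 0 °C; then 6, −78 → −20 °C; aqueous work-up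
Reagents that add atoms: none
Why: Directed ortho-metalation is unambiguous because the two free positions of 8 are equivalent by symmetry and each lies between OMOM and OMe, and in the Weinreb ketone synthesis the chelated tetrahedral intermediate blocks over-addition and keeps the enolisable ketone masked until the quench, so the stereocentre should survive.

Step 6
Reactants: 10 (R)-2-methoxy-1-[2,3,4-trimethoxy-6-(methoxymethoxy)phenyl]-3-(2,4,5-trimethoxyphenyl)propan-1-one
Product: 11 (R)-2-methoxy-5-{2-methoxy-3-oxo-3-[2,3,4-trimethoxy-6-(methoxymethoxy)phenyl]propyl}cyclohexa-2,5-diene-1,4-dione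
Conditions: (NH4)2Ce(NO3)6 (2.1 equiv), MeCN–H2O (4:1), −10 → 0 °C, short contact time
Reagents that add atoms: water, O
Why: Oxidative demethylation of a 1,4-dimethoxyarene by tetravalent cerium should take the alkyl-substituted trialkoxy ring B, which is easier to oxidise than the acyl-substituted and fully etherified ring A, converting the para C2'/C5' methoxy pair into the quinone and leaving C4'-OMe as a vinylogous ester.

Step 7
Reactants: 11 (R)-2-methoxy-5-{2-methoxy-3-oxo-3-[2,3,4-trimethoxy-6-(methoxymethoxy)phenyl]propyl}cyclohexa-2,5-diene-1,4-dione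
Product: 14 (2R,3R)-2-(2,5-dihydroxy-4-methoxyphenyl)-3,5,6,7-tetramethoxychroman-4-one, via phenol quinone 12 (not isolated), via ortho-quinone methide 13 (not isolated)
Conditions: TFA–CH2Cl2–H2O (10:89:1), 0 °C; evaporate with toluene; then Et3N (0.3 equiv), degassed MeCN (2 mM), Ar, dark, 23 → 40 °C; AcOH quench
Reagents that add atoms: none
Why: Acid first removes the MOM group from the ring A oxygen to give 12; catalytic Et3N then removes a C2 proton, vinylogously acidic through C1'=C6'–C5'=O, and reprotonation on the C5' oxygen gives the (E)-ortho-quinone methide 13, a push–pull system stabilised by the para C4'-OMe. The ring A phenol adds to C2 of 13 in an intramolecular oxa-conjugate addition and ring B re-aromatises, so 12 to 14 is a redox-neutral isomerisation; the closest known reaction types are the base-induced tautomerisation of alkylquinones to ortho-quinone methides with nucleophilic capture and the quinone methide closure of 2-hydroxy-1,3-diarylpropanes to flavans. Ring C closes in the 6-exo-trig mode, because the attacked C2=C1' bond lies outside the new ring, unlike the 6-endo-trig closure of a chalcone. The new C2 stereocentre is controlled by the existing C3 stereocentre: the half-chair transition state with C3-OMe and the C2 aryl group both pseudo-equatorial leads to the 2,3-trans (2R,3R) isomer, and because the 2'-OH lets the closure reverse through 13 without touching C3, any cis isomer should drain to the more stable trans one. The step needs site selectivity between the two ring A oxygens flanking the ketone, secured because only the future O1 is free while the C5 oxygen is still a methyl ether (no Wessely–Moser type isomer); it also needs capture to outrun the 1,5-hydrogen shift of 13 to the α-methoxychalcone and bimolecular quinone chemistry, which the (E) geometry, the nearby phenol and high dilution should secure. Cross-oxidation of 14 by 12 should be unfavourable, since the aryloxy group at C2 makes the quinone of 14 the stronger oxidant.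

Step 8
Reactants: 14 (2R,3R)-2-(2,5-dihydroxy-4-methoxyphenyl)-3,5,6,7-tetramethoxychroman-4-one
Product: 15 (2R,3R)-2-(2,5-dihydroxy-4-methoxyphenyl)-5-hydroxy-3,6,7-trimethoxychroman-4-one (target)
Conditions: BCl3 (4 equiv), CH2Cl2, −78 → −10 °C; H2O quench
Reagents that add atoms: none
Why: Chelation-directed aryl methyl ether cleavage by BCl3 should take only C5-OMe, the one aryl methoxy group that forms a six-membered boron chelate with the C4 carbonyl, and the low temperature should leave C3-OMe, the other aryl ethers and both stereocentres untouched.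

Compound list
1 | 1-bromo-2,4,5-trimethoxybenzene | COc1cc(OC)c(OC)cc1Br | starting material
2 | methyl (R)-glycidate | COC(=O)[C@H]1CO1 | starting material
3 | (2,4,5-trimethoxyphenyl)magnesium bromide (not isolated) | COc1cc(OC)c(OC)cc1[Mg]Br | intermediate
4 | methyl (R)-2-hydroxy-3-(2,4,5-trimethoxyphenyl)propanoate | COC(=O)[C@H](O)Cc1cc(OC)c(OC)cc1OC | intermediate
5 | methyl (R)-2-methoxy-3-(2,4,5-trimethoxyphenyl)propanoate | COC(=O)[C@H](OC)Cc1cc(OC)c(OC)cc1OC | intermediate
6 | (R)-N,2-dimethoxy-N-methyl-3-(2,4,5-trimethoxyphenyl)propanamide | CON(C)C(=O)[C@H](OC)Cc1cc(OC)c(OC)cc1OC | intermediate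
7 | 3,4,5-trimethoxyphenol | COc1cc(O)cc(OC)c1OC | starting material
8 | 1,2,3-trimethoxy-5-(methoxymethoxy)benzene | COCOc1cc(OC)c(OC)c(OC)c1 | intermediate
9 | [2,3,4-trimethoxy-6-(methoxymethoxy)phenyl]lithium (not isolated) | [Li]c1c(OCOC)cc(OC)c(OC)c1OC | intermediate
10 | (R)-2-methoxy-1-[2,3,4-trimethoxy-6-(methoxymethoxy)phenyl]-3-(2,4,5-trimethoxyphenyl)propan-1-one | COCOc1cc(OC)c(OC)c(OC)c1C(=O)[C@H](OC)Cc1cc(OC)c(OC)cc1OC | intermediate
11 | (R)-2-methoxy-5-{2-methoxy-3-oxo-3-[2,3,4-trimethoxy-6-(methoxymethoxy)phenyl]propyl}cyclohexa-2,5-diene-1,4-dione | COCOc1cc(OC)c(OC)c(OC)c1C(=O)[C@H](OC)CC1=CC(=O)C(OC)=CC1=O | intermediate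
12 | (R)-2-[3-(6-hydroxy-2,3,4-trimethoxyphenyl)-2-methoxy-3-oxopropyl]-5-methoxycyclohexa-2,5-diene-1,4-dione (not isolated) | COc1cc(O)c(C(=O)[C@H](OC)CC2=CC(=O)C(OC)=CC2=O)c(OC)c1OC | intermediate
13 | (R,E)-4-hydroxy-6-[3-(6-hydroxy-2,3,4-trimethoxyphenyl)-2-methoxy-3-oxopropylidene]-3-methoxycyclohexa-2,4-dien-1-one (not isolated) | COc1cc(O)c(C(=O)[C@H](OC)/C=C2\C=C(O)C(OC)=CC2=O)c(OC)c1OC | intermediate
14 | (2R,3R)-2-(2,5-dihydroxy-4-methoxyphenyl)-3,5,6,7-tetramethoxychroman-4-one | COc1cc(O)c([C@H]2Oc3cc(OC)c(OC)c(OC)c3C(=O)[C@@H]2OC)cc1O | intermediate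
15 | (2R,3R)-2-(2,5-dihydroxy-4-methoxyphenyl)-5-hydroxy-3,6,7-trimethoxychroman-4-one | COc1cc(O)c([C@H]2Oc3cc(OC)c(OC)c(O)c3C(=O)[C@@H]2OC)cc1O | target

Total step count: 8. Longest linear sequence: 7 (steps 1, 2, 3, 5, 6, 7, 8).

Steps most likely to fail

Step 7.
- What may go wrong: the tautomerisation may be too slow under mild base. The quinone methide may also leak by 1,5-hydrogen shift into the chalcone manifold, which erodes the C3 configuration, or it may dimerise or exchange redox state with the product.
- Fallback (sets out from 10, comes back at 14): the ring is closed at the arene oxidation level by hydride abstraction, and ring B is adjusted afterwards.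
- The MOM group of 10 is removed with TFA in CH2Cl2 to give the free phenol (R)-1-(6-hydroxy-2,3,4-trimethoxyphenyl)-2-methoxy-3-(2,4,5-trimethoxyphenyl)propan-1-one F1.
- DDQ in CH2Cl2 abstracts hydride from the benzylic CH2 of the electron-rich trimethoxyphenyl ring, and the phenol captures the cation. This is the oxidative benzylic C–H etherification used for flavans, with trans control from C3. It should give (2R,3R)-3,5,6,7-tetramethoxy-2-(2,4,5-trimethoxyphenyl)chroman-4-one F2.
- (NH4)2Ce(NO3)6 in aqueous MeCN converts ring B into 2-methoxy-5-[(2R,3R)-3,5,6,7-tetramethoxy-4-oxochroman-2-yl]cyclohexa-2,5-diene-1,4-dione F3, and Na2S2O4 reduces this quinone to 14.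

Step 6.
- What may go wrong: poor chemoselectivity between the two electron-rich rings (over-oxidation of ring A), oxidative biaryl coupling of ring B, or early loss of the MOM group while oxidant is still present.
- Fallback (sets out from 10, comes back at 11): the chemical oxidant is replaced by potential-controlled anodic bis-ketalisation.
- Electrolysis of 10 in MeOH (LiClO4, 2,6-lutidine buffer, carbon anode), at a potential just above the oxidation wave of ring B, should give the quinone bis(dimethyl ketal) (R)-2-methoxy-3-(3,3,4,6,6-pentamethoxycyclohexa-1,4-dien-1-yl)-1-[2,3,4-trimethoxy-6-(methoxymethoxy)phenyl]propan-1-one F4.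
- Mild hydrolysis of the ketals with dilute aqueous AcOH in acetone then returns 11.

Step 8.
- What may go wrong: poor site selectivity among five methyl ethers. The Lewis acid may also ionise the O1–C2 bond, assisted by the free 2'-OH, leading to epimerisation or re-closure through the newly freed C5 oxygen.
- Fallback (sets out from 14, comes back at 15): the donor ability of ring B is switched off before the demethylation.
- Ac2O and pyridine convert 14 into (2R,3R)-2-(2,5-diacetoxy-4-methoxyphenyl)-3,5,6,7-tetramethoxychroman-4-one F5.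
- BCl3 at low temperature then cleaves only the chelated C5-OMe to give (2R,3R)-2-(2,5-diacetoxy-4-methoxyphenyl)-5-hydroxy-3,6,7-trimethoxychroman-4-one F6.
- Neutral hydrolysis of the aryl acetates with NH4OAc in aqueous MeOH at 23 °C releases 15.

Further compounds
F1 | step 7 | (R)-1-(6-hydroxy-2,3,4-trimethoxyphenyl)-2-methoxy-3-(2,4,5-trimethoxyphenyl)propan-1-one | COc1cc(O)c(C(=O)[C@H](OC)Cc2cc(OC)c(OC)cc2OC)c(OC)c1OC
F2 | step 7 | (2R,3R)-3,5,6,7-tetramethoxy-2-(2,4,5-trimethoxyphenyl)chroman-4-one | COc1cc(OC)c([C@H]2Oc3cc(OC)c(OC)c(OC)c3C(=O)[C@@H]2OC)cc1OC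
F3 | step 7 | 2-methoxy-5-[(2R,3R)-3,5,6,7-tetramethoxy-4-oxochroman-2-yl]cyclohexa-2,5-diene-1,4-dione | COC1=CC(=O)C([C@H]2Oc3cc(OC)c(OC)c(OC)c3C(=O)[C@@H]2OC)=CC1=O
F4 | step 6 | (R)-2-methoxy-3-(3,3,4,6,6-pentamethoxycyclohexa-1,4-dien-1-yl)-1-[2,3,4-trimethoxy-6-(methoxymethoxy)phenyl]propan-1-one | COCOc1cc(OC)c(OC)c(OC)c1C(=O)[C@H](OC)CC1=CC(OC)(OC)C(OC)=CC1(OC)OC
F5 | step 8 | (2R,3R)-2-(2,5-diacetoxy-4-methoxyphenyl)-3,5,6,7-tetramethoxychroman-4-one | COc1cc(OC(C)=O)c([C@H]2Oc3cc(OC)c(OC)c(OC)c3C(=O)[C@@H]2OC)cc1OC(C)=O
F6 | step 8 | (2R,3R)-2-(2,5-diacetoxy-4-methoxyphenyl)-5-hydroxy-3,6,7-trimethoxychroman-4-one | COc1cc(OC(C)=O)c([C@H]2Oc3cc(OC)c(OC)c(O)c3C(=O)[C@@H]2OC)cc1OC(C)=O
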